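Everything rests on disconnecting the C–C bond between the aminal CH (C6, bonded to the pyrrole N and one urea NH) and the quaternary aminal carbon (C10a, bonded to the lactam N and the other urea NH), the bond shared by the imidazolidinone and pyrazinone rings. The key step exploits that C10a is the α-carbon of an N-acylproline ester and C6 a formic-acid-level carbon on the pyrrole N: in tert-butyl N-(4,5-dibromopyrrole-2-carbonyl)prolinate carrying CH=N–S(O)tBu on the pyrrole N, a sulfinyl-directed intramolecular Mannich cyclisation of the ester enolate closes the pyrazinone ring and sets both stereocentres at once. Curtius rearrangement then turns the carboxyl into the second urea nitrogen.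

Key step: step 4

Assumption: the sulfinyl group is taken to steer the enolate through the closed, lithium-chelated transition state known for alkali ester enolate additions to N-sulfinyl aldimines; should the open mode prevail, (R)-tert-butanesulfinamide is used in step 2 and nothing else changes. Compound 1 is taken as commercially available. The labels C6 and C10a (phakellstatin numbering) are used for the two stereocentres in all intermediates.

Step 1
Reactants: 1 2,2,2-trichloro-1-(4,5-dibromo-1H-pyrrol-2-yl)ethan-1-one; 2 tert-butyl L-prolinate
Product: 3 tert-butyl (S)-1-(4,5-dibromo-1H-pyrrole-2-carbonyl)pyrrolidine-2-carboxylate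
Conditions: Et3N (cat.), MeCN, rt
Reagents that add atoms: none
Why: Haloform-type acylation, in which the secondary amine attacks the trichloromethyl ketone and chloroform leaves, is the standard way to pyrrole-2-carboxamides, and the proline centre needs no care because step 4 erases and resets it.

Step 2
Reactants: 4 (S)-tert-butanesulfinamide; 5 triethyl orthoformate
Product: 6 ethyl N-[(S)-tert-butylsulfinyl]formimidate
Conditions: 5 (neat, excess), p-TsOH (1 mol %), 80 °C, EtOH distilled off
Reagents that add atoms: none
Why: Acid-catalysed condensation of a primary sulfinamide with an orthoester gives the N-sulfinyl imidate, driven by removal of ethanol, with no bond change at sulfur.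

Step 3
Reactants: 3 tert-butyl (S)-1-(4,5-dibromo-1H-pyrrole-2-carbonyl)pyrrolidine-2-carboxylate; 6 ethyl N-[(S)-tert-butylsulfinyl]formimidate
Product: 7 tert-butyl (S)-1-{4,5-dibromo-1-[(E)-{[(S)-tert-butylsulfinyl]imino}methyl]-1H-pyrrole-2-carbonyl}pyrrolidine-2-carboxylate
Conditions: Cs2CO3 (0.2 equiv), 5 Å MS, MeCN, 50 °C
Reagents that add atoms: none
Why: Amidine formation from an imidate, in which the pyrrolide (N–H acidified by the 2-acyl group and two bromines) adds to the imidate carbon and ethoxide leaves, should be pulled to the E-formamidine by uptake of ethanol on the sieves, while the bulky tert-butyl ester resists attack by the pyrrolide.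

Step 4
Reactants: 7 tert-butyl (S)-1-{4,5-dibromo-1-[(E)-{[(S)-tert-butylsulfinyl]imino}methyl]-1H-pyrrole-2-carbonyl}pyrrolidine-2-carboxylate
Product: 10 tricyclic sulfinamide ester (pyrazinone ring closed; NH–S(O)tBu on C6 and CO2tBu on C10a, cis; (S) at sulfur, (R) at C6, (R) at C10a), via lithium ester enolate 8 (not isolated), via N-lithio sulfinamide 9 (not isolated)
Conditions: LiHMDS (1.1 equiv), THF, −78 °C; AcOH, −78 °C
Reagents that add atoms: none
Why: Proposed new method: LiHMDS removes the α-H of the N-acylproline ester (C10a) and the lithium enolate 8 adds through carbon to the formamidine carbon C6, which is imine-like because the pyrrole lone pair is held in the aromatic sextet and by the 2-acyl group, and the N-lithio aminal 9 should persist at −78 °C, as the tetrahedral adducts of N-acylpyrroles do, until it is protonated cold. The closest known reaction type is the Mannich addition of alkali ester enolates to N-tert-butanesulfinyl aldimines, which has not been shown on an N-sulfinyl amidine carbon. The pyrazinone ring is closed in a 6-(enolexo)-exo-trig mode. C6 is controlled by the (S)-sulfinyl group: in the lithium-bridged chair (Li on enolate O, imine N and sulfinyl O, tert-butyl turned away) the enolate reaches the Re face of C6 (imine N > pyrrole N > H). C10a is set relative to C6 by the same chair, in which the E-formamidine holds the pyrrole N axial, so that the tether through the pyrrole carbonyl delivers NH–S and CO2tBu cis. The step needs C-attack without loss of pyrrolide and the cis relation that the later urea closure requires, which the low temperature with a cold quench and the fused chair–tether geometry should secure.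

Step 5
Reactants: 10 tricyclic sulfinamide ester
Product: 11 cis amino acid hydrochloride (NH3Cl on C6, (S); CO2H on C10a, (R))
Conditions: HCl (4 M in 1,4-dioxane), CH2Cl2, 0 °C to rt; evaporation, trituration with Et2O
Reagents that add atoms: hydrogen chloride, Cl
Why: Acidolysis with anhydrous HCl cleaves the N–S bond (as sulfinyl chloride) and the tert-butyl ester (as isobutene) in one operation, and the aminal should survive because the protonated amine cannot expel the pyrrole nitrogen and no water is present, so both stereocentres are kept.

Step 6
Reactants: 11 cis amino acid hydrochloride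
Product: 14 dibromophakellstatin, via acyl azide 12 (not isolated), via isocyanate 13 (not isolated)
Conditions: DPPA (1.2 equiv), Et3N (2.5 equiv), DMF, 0 °C to rt, then 70 °C
Reagents that add atoms: diphenylphosphoryl azide, [N-]=[N+]=NP(=O)(Oc1ccccc1)Oc1ccccc1
Why: Curtius rearrangement, in which acyl azide 12 loses N2 with migration of C10a under retention, gives isocyanate 13, and the cis amine on C6 adds to it to close the cis-fused imidazolidinone, as known for β-amino acids giving cyclic ureas.

Compound list
1 | 2,2,2-trichloro-1-(4,5-dibromo-1H-pyrrol-2-yl)ethan-1-one | O=C(c1cc(Br)c(Br)[nH]1)C(Cl)(Cl)Cl | starting material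
2 | tert-butyl L-prolinate, tert-butyl (S)-pyrrolidine-2-carboxylate | CC(C)(C)OC(=O)[C@@H]1CCCN1 | starting material
3 | tert-butyl (S)-1-(4,5-dibromo-1H-pyrrole-2-carbonyl)pyrrolidine-2-carboxylate | CC(C)(C)OC(=O)[C@@H]1CCCN1C(=O)c1cc(Br)c(Br)[nH]1 | intermediate
4 | (S)-tert-butanesulfinamide, (S)-2-methylpropane-2-sulfinamide | CC(C)(C)[S@](=O)N | starting material
5 | triethyl orthoformate | CCOC(OCC)OCC | starting material
6 | ethyl N-[(S)-tert-butylsulfinyl]formimidate | CC(C)(C)[S@](=O)N=COCC | intermediate
7 | tert-butyl (S)-1-{4,5-dibromo-1-[(E)-{[(S)-tert-butylsulfinyl]imino}methyl]-1H-pyrrole-2-carbonyl}pyrrolidine-2-carboxylate | CC(C)(C)[S@](=O)/N=C/n1c(Br)c(Br)cc1C(=O)N1CCC[C@H]1C(=O)OC(C)(C)C | intermediate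
8 | lithium ester enolate of 7 (C10a planar) | CC(C)(C)[S@](=O)/N=C/n1c(Br)c(Br)cc1C(=O)N1CCCC1=C([O-])OC(C)(C)C.[Li+] | intermediate
9 | N-lithio sulfinamide of 10 (cyclised adduct before quench) | CC(C)(C)[S@](=O)[N-][C@H]1n2c(Br)c(Br)cc2C(=O)N2CCC[C@]12C(=O)OC(C)(C)C.[Li+] | intermediate
10 | tricyclic sulfinamide ester: dibromopyrrole–pyrazinone–pyrrolidine tricycle with NH–S(O)tBu on C6 and CO2tBu on C10a, cis; (S) at sulfur, (R) at C6, (R) at C10a | CC(C)(C)[S@](=O)N[C@H]1n2c(Br)c(Br)cc2C(=O)N2CCC[C@]12C(=O)OC(C)(C)C | intermediate
11 | cis amino acid hydrochloride: same tricycle with NH3Cl on C6 (S) and CO2H on C10a (R) | Cl.N[C@H]1n2c(Br)c(Br)cc2C(=O)N2CCC[C@]12C(=O)O | intermediate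
12 | acyl azide of 11 (free amine on C6; configuration as in 11) | N[C@H]1n2c(Br)c(Br)cc2C(=O)N2CCC[C@]12C(=O)N=[N+]=[N-] | intermediate
13 | isocyanate on C10a, amine on C6, cis (both centres spatially as in 11) | N[C@H]1n2c(Br)c(Br)cc2C(=O)N2CCC[C@]12N=C=O | intermediate
14 | dibromophakellstatin, (S) at C6, (R) at C10a | O=C1N[C@H]2n3c(cc(Br)c3Br)C(=O)N3CCC[C@]23N1 | target

Total step count: 6. Longest linear sequence: 5 (steps 1, 3, 4, 5, 6).

Steps most likely to fail

Step 4 (Proposed new method). After the C–C bond has formed, the nitrogen anion may expel the pyrrolide and reopen the ring, or the facial and cis/trans selectivities may be poor.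

Step 3. The imidoyl transfer to the weakly nucleophilic pyrrolide may stall on the side of imidate and pyrrole, or the pyrrolide may attack the ester instead. The fallback sets out from 3 and comes back at 7. Compound 3 is heated with triethyl orthoformate 5 and catalytic p-TsOH at 130 °C with distillation of ethanol, the method used for N-protection of azoles, to give the N-(diethoxymethyl)pyrrole amide F1. Exchange with sulfinamide 4 (PPTS cat., toluene, 80 °C, ethanol removed) should then give 7.

Step 6. The free amine on C6 may compete for the activated carboxyl (oligomer or β-lactam), or the ammonium carboxylate may fragment with loss of CO2 and ammonia before the azide forms. The fallback sets out from 11 and comes back at 14. Boc2O and NaHCO3 in THF/H2O give the N-Boc amino acid F2. DPPA and Et3N in toluene at 80 °C should give the N-Boc cyclic urea F3, the carbamate N–H trapping the isocyanate. TFA in CH2Cl2 then gives 14.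

Further compounds
F1 | step 3 | tert-butyl (S)-1-[4,5-dibromo-1-(diethoxymethyl)-1H-pyrrole-2-carbonyl]pyrrolidine-2-carboxylate | CCOC(OCC)n1c(Br)c(Br)cc1C(=O)N1CCC[C@H]1C(=O)OC(C)(C)C
F2 | step 6 | N-Boc cis amino acid: NHBoc on C6, CO2H on C10a | CC(C)(C)OC(=O)N[C@H]1n2c(Br)c(Br)cc2C(=O)N2CCC[C@]12C(=O)O
F3 | step 6 | N-Boc dibromophakellstatin, Boc on the urea N bonded to C6 | O=C1N(C(=O)OC(C)(C)C)[C@H]2n3c(cc(Br)c3Br)C(=O)N3CCC[C@]23N1
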